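The plan rests on cutting the C2–C3 bond of the dihydropyran (ring O1, C2, C3, C4=C5, C6) after simplifying the acrylic unit on C2 to a carboxyl group. The unit C2–C3–C4=C5 with O1 on C2 is then the product pattern of an Ireland–Claisen rearrangement. One [3,3] shift of the silyl ketene acetal of a (6R)-6-vinyl-6-homofarnesyl-1,4-dioxan-2-one forms C2–C3, closes the pyran ring, places the C4=C5 alkene next to the chain on C5 and transfers the configuration of the tertiary carbinol carbon to C2. The carbinol centre comes from a tartrate-controlled epoxidation; the carboxyl carbon is finally converted into the acrylic α-carbon.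

Key step: step 7

Remark: "homofarnesyl" stands for the (3E,7E)-4,8,12-trimethyltrideca-3,7,11-trien-1-yl group; its two E-alkenes come unchanged from 1. The sense of the tartrate in step 2 is assigned from the rule that L-(+)-tartrate leads to (S)-2-alkylglycidols.

Step 1
Reactants: 1 (2E,6E)-farnesyl bromide; 2 2-methylprop-2-en-1-ol
Product: 4 2-homofarnesylprop-2-en-1-ol [(5E,9E)-6,10,14-trimethyl-2-methylidenepentadeca-5,9,13-trien-1-ol], via dilithio dianion 3 (not isolated)
Conditions: 2, n-BuLi (2.2 equiv), TMEDA, Et2O–hexane, 0 °C → rt; then 1, THF, −78 → 0 °C; H2O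
Reagents that add atoms: none
Why: Dianion alkylation: double lithiation of 2 gives a 2-(oxidomethyl)allyllithium whose carbon terminus is the nucleophile and, being a symmetrical allyl anion, gives one constitution from either end, so SN2 displacement of the primary allylic bromide should add the farnesyl unit as a homofarnesyl chain with both E-alkenes unchanged.

Step 2
Reactants: 4 2-homofarnesylprop-2-en-1-ol
Product: 5 [(2R)-2-homofarnesyloxiran-2-yl]methanol
Conditions: Ti(OiPr)4 (10 mol%), D-(−)-DIPT (12 mol%), t-BuOOH, 4 Å MS, CH2Cl2, −20 °C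
Reagents that add atoms: tert-butyl hydroperoxide, CC(C)(C)OO
Why: Sharpless asymmetric epoxidation: titanium binds the allylic hydroxyl, so of the four alkenes only the 1,1-disubstituted allylic one should be oxidised, and the D-(−)-tartrate (mirror image of the L-(+)-ligand that leads to (S)-2-alkylglycidols) should deliver oxygen to the face that sets the quaternary centre as R.

Step 3
Reactants: 5 [(2R)-2-homofarnesyloxiran-2-yl]methanol
Product: 6 (2S)-2-homofarnesyloxirane-2-carbaldehyde
Conditions: Dess–Martin periodinane, pyridine, CH2Cl2, 0 °C → rt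
Reagents that add atoms: none
Why: Dess–Martin oxidation under buffered, non-aqueous conditions should stop at the aldehyde and spare the 2,2-disubstituted epoxide and the alkenes; the centre has no α-hydrogen and cannot epimerise, and its descriptor becomes S only because CHO now outranks the ring CH2.

Step 4
Reactants: 6 (2S)-2-homofarnesyloxirane-2-carbaldehyde
Product: 7 (2R)-2-ethenyl-2-homofarnesyloxirane
Conditions: Ph3PCH3Br, KHMDS, THF, 0 °C; then 6, −78 → 0 °C
Reagents that add atoms: methyltriphenylphosphonium bromide, C[P+](c1ccccc1)(c1ccccc1)c1ccccc1.[Br-]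
Why: Wittig methylenation with the non-stabilised ylide should convert the hindered aldehyde into the vinyl group at low temperature without opening the epoxide; the centre is untouched and is again R by priority (ring CH2 over vinyl).

Step 5
Reactants: 7 (2R)-2-ethenyl-2-homofarnesyloxirane; 8 ethylene glycol
Product: 9 (3R,6E,10E)-3-[(2-hydroxyethoxy)methyl]-7,11,15-trimethylhexadeca-1,6,10,14-tetraen-3-ol
Conditions: 8 (20 equiv), KOt-Bu (0.3 equiv), 1,4-dioxane, 90 °C
Reagents that add atoms: none
Why: Base-catalysed SN2 ring opening of a terminal epoxide: potassium 2-hydroxyethoxide should attack the unsubstituted CH2 and not the quaternary allylic carbon, so the C–O bond of the carbinol centre is never broken and its R configuration is kept, while the large excess of glycol suppresses double alkylation.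

Step 6
Reactants: 9 (3R,6E,10E)-3-[(2-hydroxyethoxy)methyl]-7,11,15-trimethylhexadeca-1,6,10,14-tetraen-3-ol
Product: 12 (6R)-6-ethenyl-6-homofarnesyl-1,4-dioxan-2-one, via hydroxy aldehyde 10 (not isolated), via lactol 11 (not isolated)
Conditions: TEMPO (0.2 equiv), PhI(OAc)2 (2.4 equiv), CH2Cl2, rt
Reagents that add atoms: none
Why: Oxoammonium-mediated oxidative lactonisation: only the primary alcohol can be oxidised, the α-alkoxy aldehyde 10 should be trapped by the tertiary hydroxyl as the six-membered lactol 11, and a second oxidation should give the lactone without strong acid, which spares the tertiary allylic C–O bond and the trisubstituted alkenes.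

Step 7
Reactants: 12 (6R)-6-ethenyl-6-homofarnesyl-1,4-dioxan-2-one
Product: 15 (2R)-5-homofarnesyl-3,6-dihydro-2H-pyran-2-carboxylic acid, via silyl ketene acetal 13 (not isolated), via trimethylsilyl ester 14 (not isolated)
Conditions: TMSCl, Et3N, LiHMDS, THF, −78 °C → rt; PhMe, 90 °C; then H2O, pH 4 buffer
Reagents that add atoms: none
Why: Kinetic deprotonation of lactone 12 at C3 in the presence of TMSCl gives the cyclic O-silyl ketene acetal 13, whose C3 and vinyl terminus are joined in a concerted suprafacial [3,3] shift (Ireland–Claisen rearrangement of a 6-alkenyl-1,4-dioxan-2-one, a known route to 3,6-dihydro-2H-pyran-2-carboxylic acids) that forms C2–C3, cleaves the tertiary allylic ester C–O bond and leaves the C4=C5 alkene in the new ring. The dihydropyran (O1–C2–C3–C4=C5–C6) is closed by C–C bond formation between the ketene-acetal carbon and the alkene terminus, a pericyclic closure endo to the vinyl group, while the lactone ring is opened in the same event. Because both reacting termini are held in one six-membered ring, only a boat-like transition state shaped like bicyclo[2.2.2]octane is possible, with the homofarnesyl chain and the C3 hydrogen on the bridgeheads. The new C2 centre is therefore fixed by the quaternary carbinol centre alone: the vinyl group can reach only the ring face on which it stands, and the (6R) centre maps onto (2R). The step needs complete 1,4-chirality transfer and [3,3] reactivity ahead of ionisation of the tertiary allylic C–O bond; the single accessible transition-state topology secures the first, and a neutral silyl ketene acetal in a non-polar medium without Lewis acid secures the second. Aqueous work-up cleaves the silyl ester 14 to the acid 15.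

Step 8
Reactants: 15 (2R)-5-homofarnesyl-3,6-dihydro-2H-pyran-2-carboxylic acid
Product: 17 (2R)-5-homofarnesyl-N-methoxy-N-methyl-3,6-dihydro-2H-pyran-2-carboxamide, via acyl imidazolide 16 (not isolated)
Conditions: CDI, CH2Cl2, rt; then MeNHOMe·HCl, rt
Reagents that add atoms: N,O-dimethylhydroxylamine hydrochloride, CNOC.Cl
Why: Amide formation through the acyl imidazolide: carbonyldiimidazole activates the acid without strong base, and N,O-dimethylhydroxylamine should displace imidazole to give the N-methoxy-N-methylamide with the α-alkoxy centre C2 untouched.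

Step 9
Reactants: 17 (2R)-5-homofarnesyl-N-methoxy-N-methyl-3,6-dihydro-2H-pyran-2-carboxamide
Product: 18 1-[(2R)-5-homofarnesyl-3,6-dihydro-2H-pyran-2-yl]ethan-1-one
Conditions: MeMgBr, THF, −20 → 0 °C; aq. NH4Cl
Reagents that add atoms: methylmagnesium bromide, C[Mg]Br
Why: Ketone synthesis from an N-methoxy-N-methylamide: the Grignard adduct is held as a magnesium chelate until work-up, so a single methyl group should be added and no tertiary alcohol formed, and the C2 hydrogen is not removed under these conditions.

Step 10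
Reactants: 18 1-[(2R)-5-homofarnesyl-3,6-dihydro-2H-pyran-2-yl]ethan-1-one
Product: 20 1-[(2R)-5-homofarnesyl-3,6-dihydro-2H-pyran-2-yl]ethenyl trifluoromethanesulfonate, via potassium enolate 19 (not isolated)
Conditions: KHMDS, THF, −78 °C; PhNTf2, −78 → −20 °C; aq. NH4Cl
Reagents that add atoms: N-phenyl-bis(trifluoromethanesulfonimide), O=S(=O)(N(c1ccccc1)S(=O)(=O)C(F)(F)F)C(F)(F)F
Why: Kinetic enolisation and O-triflation: the bulky amide base at −78 °C should remove a proton from the unhindered methyl group faster than the tertiary C2–H next to oxygen, and trapping of the less substituted enolate 19 should give the 1,1-disubstituted enol triflate with C2 intact.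

Step 11
Reactants: 20 1-[(2R)-5-homofarnesyl-3,6-dihydro-2H-pyran-2-yl]ethenyl trifluoromethanesulfonate
Product: 21 methyl 2-[(2R)-5-homofarnesyl-3,6-dihydro-2H-pyran-2-yl]prop-2-enoate
Conditions: Pd(OAc)2 (5 mol%), PPh3 (10 mol%), CO (1 atm), MeOH, Et3N, DMF, rt → 40 °C
Reagents that add atoms: carbon monoxide, [C-]#[O+]; methanol, CO
Why: Palladium-catalysed alkoxycarbonylation of an enol triflate: oxidative addition into the C–OTf bond, CO insertion and methanolysis of the acyl-palladium species should place the ester carbon on the alkene carbon that carried the triflate, which gives the 2-substituted acrylate without touching the isolated alkenes or the allylic ether bonds.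

Step 12
Reactants: 21 methyl 2-[(2R)-5-homofarnesyl-3,6-dihydro-2H-pyran-2-yl]prop-2-enoate
Product: 22 2-[(2R)-5-homofarnesyl-3,6-dihydro-2H-pyran-2-yl]prop-2-enoic acid
Conditions: LiOH, THF–MeOH–H2O, rt; then 1 M HCl, 0 °C, pH 3
Reagents that add atoms: lithium hydroxide, [Li+].[OH-]
Why: Ester saponification: hydroxide should cleave the methyl ester at room temperature, and removal of the C2 hydrogen would give an anion with no ester stabilisation (the ester sits on the central carbon of that allyl system), so the stereocentre should survive and careful acidification releases the target acid.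

Compound list
1 | (2E,6E)-farnesyl bromide | CC(C)=CCC/C(C)=C/CC/C(C)=C/CBr | starting material
2 | 2-methylprop-2-en-1-ol | C=C(C)CO | starting material
3 | dilithio dianion of 2 [lithium 2-(lithiomethyl)prop-2-en-1-olate] | [Li]CC(=C)CO[Li] | intermediate (not isolated)
4 | 2-homofarnesylprop-2-en-1-ol [(5E,9E)-6,10,14-trimethyl-2-methylidenepentadeca-5,9,13-trien-1-ol] | C=C(CO)CC/C=C(\C)CC/C=C(\C)CCC=C(C)C | intermediate
5 | [(2R)-2-homofarnesyloxiran-2-yl]methanol | OC[C@]1(CC/C=C(\C)CC/C=C(\C)CCC=C(C)C)CO1 | intermediate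
6 | (2S)-2-homofarnesyloxirane-2-carbaldehyde | O=C[C@]1(CC/C=C(\C)CC/C=C(\C)CCC=C(C)C)CO1 | intermediate
7 | (2R)-2-ethenyl-2-homofarnesyloxirane | C=C[C@]1(CC/C=C(\C)CC/C=C(\C)CCC=C(C)C)CO1 | intermediate
8 | ethylene glycol | OCCO | starting material
9 | (3R,6E,10E)-3-[(2-hydroxyethoxy)methyl]-7,11,15-trimethylhexadeca-1,6,10,14-tetraen-3-ol | OCCOC[C@](C=C)(CC/C=C(\C)CC/C=C(\C)CCC=C(C)C)O | intermediate
10 | 2-{[(2R)-2-hydroxy-2-homofarnesylbut-3-en-1-yl]oxy}acetaldehyde | O=CCOC[C@](C=C)(CC/C=C(\C)CC/C=C(\C)CCC=C(C)C)O | intermediate (not isolated)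
11 | (6R)-6-ethenyl-6-homofarnesyl-1,4-dioxan-2-ol (both C2 epimers) | OC1COC[C@](C=C)(CC/C=C(\C)CC/C=C(\C)CCC=C(C)C)O1 | intermediate (not isolated)
12 | (6R)-6-ethenyl-6-homofarnesyl-1,4-dioxan-2-one | O=C1COC[C@](C=C)(CC/C=C(\C)CC/C=C(\C)CCC=C(C)C)O1 | intermediate
13 | {[(2R)-2-ethenyl-2-homofarnesyl-2,3-dihydro-1,4-dioxin-6-yl]oxy}trimethylsilane | C[Si](C)(C)OC1=COC[C@](C=C)(CC/C=C(\C)CC/C=C(\C)CCC=C(C)C)O1 | intermediate (not isolated)
14 | trimethylsilyl (2R)-5-homofarnesyl-3,6-dihydro-2H-pyran-2-carboxylate | C[Si](C)(C)OC(=O)[C@H]1CC=C(CC/C=C(\C)CC/C=C(\C)CCC=C(C)C)CO1 | intermediate (not isolated)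
15 | (2R)-5-homofarnesyl-3,6-dihydro-2H-pyran-2-carboxylic acid | OC(=O)[C@H]1CC=C(CC/C=C(\C)CC/C=C(\C)CCC=C(C)C)CO1 | intermediate
16 | [(2R)-5-homofarnesyl-3,6-dihydro-2H-pyran-2-yl](1H-imidazol-1-yl)methanone | O=C([C@H]1CC=C(CC/C=C(\C)CC/C=C(\C)CCC=C(C)C)CO1)n1ccnc1 | intermediate (not isolated)
17 | (2R)-5-homofarnesyl-N-methoxy-N-methyl-3,6-dihydro-2H-pyran-2-carboxamide | CON(C)C(=O)[C@H]1CC=C(CC/C=C(\C)CC/C=C(\C)CCC=C(C)C)CO1 | intermediate
18 | 1-[(2R)-5-homofarnesyl-3,6-dihydro-2H-pyran-2-yl]ethan-1-one | CC(=O)[C@H]1CC=C(CC/C=C(\C)CC/C=C(\C)CCC=C(C)C)CO1 | intermediate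
19 | potassium 1-[(2R)-5-homofarnesyl-3,6-dihydro-2H-pyran-2-yl]ethen-1-olate | C=C(O[K])[C@H]1CC=C(CC/C=C(\C)CC/C=C(\C)CCC=C(C)C)CO1 | intermediate (not isolated)
20 | 1-[(2R)-5-homofarnesyl-3,6-dihydro-2H-pyran-2-yl]ethenyl trifluoromethanesulfonate | C=C(OS(=O)(=O)C(F)(F)F)[C@H]1CC=C(CC/C=C(\C)CC/C=C(\C)CCC=C(C)C)CO1 | intermediate
21 | methyl 2-[(2R)-5-homofarnesyl-3,6-dihydro-2H-pyran-2-yl]prop-2-enoate | C=C(C(=O)OC)[C@H]1CC=C(CC/C=C(\C)CC/C=C(\C)CCC=C(C)C)CO1 | intermediate
22 | 2-[(2R)-5-homofarnesyl-3,6-dihydro-2H-pyran-2-yl]prop-2-enoic acid | C=C(C(=O)O)[C@H]1CC=C(CC/C=C(\C)CC/C=C(\C)CCC=C(C)C)CO1 | target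

Total step count: 12. Longest linear sequence: 12 steps (1 and 2 to 22).

Steps most likely to fail

Step 7. The ketene acetal may ionise at the tertiary allylic C–O bond (elimination or 1,3-shifted products), or it may be hydrolysed back to the lactone before the strained boat transition state is reached. The fallback sets out from 4 and comes back at 15; it closes the ring by metathesis and takes C2 from the chiral pool. Alcohol 4 would be converted (CBr4, PPh3, CH2Cl2, 0 °C) into (5E,9E)-2-(bromomethyl)-6,10,14-trimethylpentadeca-1,5,9,13-tetraene F1. This bromide would O-alkylate commercial methyl (R)-2-hydroxypent-4-enoate, COC(=O)[C@H](O)CC=C, under silver(I) oxide in ether to give methyl (2R)-2-[(2-homofarnesylprop-2-en-1-yl)oxy]pent-4-enoate F2 without touching the stereocentre. Ring-closing metathesis (second-generation Grubbs catalyst, CH2Cl2, 40 °C) between the monosubstituted and the 1,1-disubstituted terminal alkene, which should react ahead of the trisubstituted chain alkenes, would give methyl (2R)-5-homofarnesyl-3,6-dihydro-2H-pyran-2-carboxylate F3. Saponification with LiOH would return acid 15.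

Step 1. The allyl dianion may attack the farnesyl bromide at its tertiary terminus (SN2′), couple reductively, or be formed incompletely. The fallback sets out from 1 and comes back at 4 by enolate and carbonylation chemistry. Ethyl acetoacetate (NaOEt, EtOH) would be alkylated by 1 to ethyl (4E,8E)-2-acetyl-5,9,13-trimethyltetradeca-4,8,12-trienoate F4. Saponification and decarboxylation (aq. NaOH, then mild acid and warming) would give (5E,9E)-6,10,14-trimethylpentadeca-5,9,13-trien-2-one F5. Kinetic enolisation on the methyl side (KHMDS, −78 °C) and trapping with PhNTf2 would give (5E,9E)-6,10,14-trimethylpentadeca-1,5,9,13-tetraen-2-yl trifluoromethanesulfonate F6. Palladium-catalysed methoxycarbonylation (Pd(OAc)2, PPh3, CO, MeOH, Et3N) would give methyl (5E,9E)-6,10,14-trimethyl-2-methylidenepentadeca-5,9,13-trienoate F7, and 1,2-reduction with DIBAL-H (CH2Cl2, −78 °C) would return 4.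

Step 5. The bulky, weakly nucleophilic hydroxyethoxide may open the CH2 next to the fully substituted carbon too slowly, and the glycol may be alkylated twice. The fallback sets out from 7 and comes back at 12; it replaces steps 5 and 6 by hydrolysis, ether formation and lactonisation. Hydroxide (KOH, DMSO–H2O, 80 °C) would open the epoxide at CH2 to give (2R,5E,9E)-2-ethenyl-6,10,14-trimethylpentadeca-5,9,13-triene-1,2-diol F8 with the carbinol centre untouched. Its primary alkoxide (NaH, THF) would be alkylated with bromoacetic acid to 2-{[(2R)-2-hydroxy-2-homofarnesylbut-3-en-1-yl]oxy}acetic acid F9. Carbodiimide lactonisation (EDC·HCl, DMAP, CH2Cl2) under non-acidic conditions would close dioxanone 12.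

Further compounds
F1 | step 7 | (5E,9E)-2-(bromomethyl)-6,10,14-trimethylpentadeca-1,5,9,13-tetraene | BrCC(=C)CC/C=C(\C)CC/C=C(\C)CCC=C(C)C
F2 | step 7 | methyl (2R)-2-[(2-homofarnesylprop-2-en-1-yl)oxy]pent-4-enoate | COC(=O)[C@@H](CC=C)OCC(=C)CC/C=C(\C)CC/C=C(\C)CCC=C(C)C
F3 | step 7 | methyl (2R)-5-homofarnesyl-3,6-dihydro-2H-pyran-2-carboxylate | COC(=O)[C@H]1CC=C(CC/C=C(\C)CC/C=C(\C)CCC=C(C)C)CO1
F4 | step 1 | ethyl (4E,8E)-2-acetyl-5,9,13-trimethyltetradeca-4,8,12-trienoate | CCOC(=O)C(C(C)=O)C/C=C(\C)CC/C=C(\C)CCC=C(C)C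
F5 | step 1 | (5E,9E)-6,10,14-trimethylpentadeca-5,9,13-trien-2-one | CC(=O)CC/C=C(\C)CC/C=C(\C)CCC=C(C)C
F6 | step 1 | (5E,9E)-6,10,14-trimethylpentadeca-1,5,9,13-tetraen-2-yl trifluoromethanesulfonate | C=C(OS(=O)(=O)C(F)(F)F)CC/C=C(\C)CC/C=C(\C)CCC=C(C)C
F7 | step 1 | methyl (5E,9E)-6,10,14-trimethyl-2-methylidenepentadeca-5,9,13-trienoate | C=C(C(=O)OC)CC/C=C(\C)CC/C=C(\C)CCC=C(C)C
F8 | step 5 | (2R,5E,9E)-2-ethenyl-6,10,14-trimethylpentadeca-5,9,13-triene-1,2-diol | OC[C@](C=C)(CC/C=C(\C)CC/C=C(\C)CCC=C(C)C)O
F9 | step 5 | 2-{[(2R)-2-hydroxy-2-homofarnesylbut-3-en-1-yl]oxy}acetic acid | OC(=O)COC[C@](C=C)(CC/C=C(\C)CC/C=C(\C)CCC=C(C)C)O
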